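**Assumptions**
- Isofraxidin (7-hydroxy-6,8-dimethoxycoumarin) is a catalogue compound, and I take it as the commercial starting material. The key unit, the 2,4-dimethoxyresorcinol-type coumarin core, is not readily available any other way.
- The target SMILES has no stereocenters, and the C4–C4' biaryl axis is not configurationally stable. There is therefore no enantiomer to control. The only stereocenters in the route are the two transient C4/C4' centers in compound 4, a meso/dl mixture that is destroyed in Step 3.
- Only substrates and atom-contributing reagents are numbered. Bulk reagents such as base, Mg, TMSCl, DDQ and HCl are named in the conditions.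

**Retrosynthesis**
1. Target 6 comes from bis-MOM ether 5 by acid removal of the MOM groups.
2. 5 comes from the bis(3,4-dihydrocoumarin) 4 by DDQ dehydrogenation, which re-forms both C3=C4 bonds.
3. 4 comes from two molecules of 7-O-MOM-isofraxidin (3) by reductive β,β-hydrodimerization, which forms the C4–C4' bond.
4. 3 comes from commercial isofraxidin (1) by MOM protection of the 7-OH.
5. Both coumarin rings are already present in 1, so no ring is built. The only bond formed is C4–C4'.

**Route**

**Step 1**
Reactants: 1 isofraxidin (7-hydroxy-6,8-dimethoxycoumarin); 2 chloromethyl methyl ether (MOMCl)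
Product: 3, 7-O-(methoxymethyl)isofraxidin, i.e. 6,8-dimethoxy-7-(methoxymethoxy)-2H-chromen-2-one
Conditions: MOMCl, i-Pr2NEt, CH2Cl2, 0 °C → rt
Reagents that add atoms: MOMCl, COCCl (adds the CH2OCH3 group)
Why: The hindered phenol is O-alkylated (Williamson-type) under mild base. The MOM ether survives the reductive and oxidative steps that follow, and it is removed by acid without opening the lactone. No stereocenter is formed.

**Step 2**
Reactants: 3 (2 equiv)
Product: 4, 4,4'-bi[6,8-dimethoxy-7-(methoxymethoxy)-3,4-dihydrocoumarin], as a meso/dl mixture
Conditions: Mg turnings, TMSCl, DMF, 0 °C → rt; aq. NH4Cl work-up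
Reagents that add atoms: none (TMSCl is lost as silyl ketene acetal and then siloxane on work-up; the added H atoms come from water)
Why: Mg/TMSCl reductive dimerization of α,β-unsaturated esters gives β,β-coupling. Single-electron reduction gives the coumarin radical anion, which is trapped as the silyl ketene acetal and couples at the electrophilic C4, forming the C4–C4' bond. The two new C4 stereocenters form as a mixture, which does not matter because both are removed in Step 3.

**Step 3**
Reactants: 4
Product: 5, 4,4'-bi[6,8-dimethoxy-7-(methoxymethoxy)coumarin]
Conditions: DDQ (3 equiv), 1,4-dioxane, reflux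
Reagents that add atoms: none (DDQ ends up as DDQH2)
Why: This is a DDQ hydride-abstraction dehydrogenation. The C4–H is benzylic and para to the 7-oxygen, so the C4 cation is well stabilized. Loss of H3 then gives the conjugated coumarin, and this happens at both halves. Both C4 stereocenters become sp2, so the mixture converges to a single achiral product.

**Step 4**
Reactants: 5
Product: 6 (target)
Conditions: 3 M HCl, THF/MeOH (1:1), 50 °C
Reagents that add atoms: none (the MOM groups leave as CH2(OMe)2 or MeOCH2OMe)
Why: Acid-catalysed MOM acetal hydrolysis frees both 7-OH groups. The aryl methyl ethers and the coumarin lactones are stable to these conditions.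

**Compound list**

| # | Name | SMILES | Role |
|---|---|---|---|
| 1 | Isofraxidin | COc1cc2ccc(=O)oc2c(OC)c1O | starting material |
| 2 | Chloromethyl methyl ether (MOMCl) | COCCl | reagent/starting material |
| 3 | 7-O-MOM-isofraxidin | COc1cc2ccc(=O)oc2c(OC)c1OCOC | intermediate |
| 4 | 4,4'-Bi(7-MOMO-6,8-dimethoxy-3,4-dihydrocoumarin), meso/dl mixture | COc1cc2c(c(OC)c1OCOC)OC(=O)CC2C3CC(=O)Oc4c(OC)c(OCOC)c(OC)cc34 | intermediate |
| 5 | Bis-MOM ether of the target | COc1cc2c(c(OC)c1OCOC)oc(=O)cc2-c3cc(=O)oc4c(OC)c(OCOC)c(OC)cc34 | intermediate |
| 6 | Target (achiral) | COc1cc2c(-c3cc(=O)oc4c(OC)c(O)c(OC)cc34)cc(=O)oc2c(OC)c1O | target |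

**Totals:** 4 steps; longest linear sequence 4 steps.

**Three steps most likely to fail, with fallbacks**
1. **Step 2 (reductive dimerization).** The electron-rich coumarin is hard to reduce, so the result may be over-reduction to the monomeric dihydrocoumarin or hydrocinnamate instead of the dimer. Fallback: build the C4–C4' bond by Ni(0) reductive homocoupling of the 4-tosyloxycoumarin. That coumarin would come from the 4-hydroxycoumarin, made from the corresponding 2-hydroxyacetophenone and diethyl carbonate/NaH. This is a different bond-forming strategy.
2. **Step 3 (DDQ dehydrogenation).** Over-oxidation, MOM cleavage by the acidic DDQH2, or incomplete conversion of the second ring could all occur. Fallback: form the bis-lactone enolate (LiHMDS), α-selenate with PhSeCl, and eliminate the selenoxide with H2O2. This replaces hydride abstraction with selenoxide syn-elimination.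
3. **Step 4 (MOM removal).** Acid with methanol could methanolyse the aryl lactone, or partly demethylate the flanking OMe groups. Fallback: protect the phenol as a benzyl ether in Step 1 and remove it at the end by transfer hydrogenolysis (Pd/C, cyclohexadiene), which avoids acid and nucleophilic solvent. The Bn group must survive the Step 3 DDQ conditions.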